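**Retrosynthetic overview** (dioxolane numbered O1–O2–C3–C4–C5, with CH2CO2Me on C3 and the side chain C1'–C15' on C5)

1. Last cut: C8'–C9' of the (7E,9E)-diene (Suzuki–Miyaura) gives an (E)-iodoalkenyl dioxolane and a (1E,4Z)-heptadienyl pinacolboronate, so no nucleophilic diene is present when the peroxide ring is made.
2. Key cut: ring bonds C3–C4 and O1–C5 together give the triethylsilyl peroxyketal of methyl acetoacetate (C3 already carrying O2–O1–Si) and a 2-methyl-1-alkene (C4=C5); forward, this is a catalytic enantioselective (3+2) annulation of a peroxycarbenium ion with the alkene.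
3. Enabling feature: C3 is a fully substituted carbon bonded to peroxide oxygen O2, a ketone carbon in disguise that can become the cation C3=O2(+)–O1Si; C4H2–C5(CH3)(alkyl)–O1 is what a 1,1-disubstituted alkene gives when attacked at its CH2 and closed at its tertiary carbon by O1.
4. Ring order: the 1,2-dioxolane is the only ring; it is formed in the key step together with both quaternary stereocentres.
5. Fragments: peroxyketal from methyl 3-methylbut-3-enoate (ozonolysis in methanol, silylation); alkene from 1-bromo-5-chloropentane (methallyl Grignard coupling, acetylide displacement, hydrozirconation–iodination); boronate from (Z)-pent-2-en-1-ol.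

Key step: step 9

Assumption: the six starting materials are taken as catalogue compounds, and because the sense of induction of the chiral acid in step 9 cannot be taken from precedent, the catalyst enantiomer (both are accessible from (R)- or (S)-BINOL) is fixed by a first experiment so that the (3R,5S) series results.

**Step 1**
Reactants: 1 methyl 3-methylbut-3-enoate
Product: 3 methyl 3-hydroperoxy-3-methoxybutanoate (racemic), via carbonyl oxide 2 (not isolated)
Conditions: O3, CH2Cl2/MeOH 4:1, −78 °C; N2 purge; no reductant; concentrated cold and used at once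
Reagents that add atoms: ozone, [O-][O+]=O; methanol, CO
Why: Ozonolysis of a 1,1-disubstituted alkene in methanol should split the primary ozonide into formaldehyde and the more substituted carbonyl oxide 2, which methanol traps as the α-methoxy hydroperoxide; the new stereocentre is racemic and is erased in step 9.

**Step 2**
Reactants: 3 methyl 3-hydroperoxy-3-methoxybutanoate
Product: 4 methyl 3-methoxy-3-[(triethylsilyl)peroxy]butanoate (racemic)
Conditions: Et3SiCl, Et3N, DMAP (cat.), CH2Cl2, 0 °C
Reagents that add atoms: chlorotriethylsilane, CC[Si](Cl)(CC)CC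
Why: O-silylation of a hydroperoxide (more acidic and more nucleophilic than an alcohol) with a chlorosilane and an amine base is standard and gives the silyl peroxyketal that serves as peroxycarbenium precursor.

**Step 3**
Reactants: 5 1-bromo-5-chloropentane; 6 2-methylallylmagnesium chloride
Product: 7 8-chloro-2-methyloct-1-ene
Conditions: Li2CuCl4 (2 mol %), THF, −20 → 20 °C
Reagents that add atoms: none
Why: Copper-catalysed Tamura–Kochi alkylation of an allylic Grignard reagent; the C–Br bond reacts far faster than the C–Cl bond, so the chloride remains as the handle for step 4.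

**Step 4**
Reactants: 7 8-chloro-2-methyloct-1-ene; 8 lithium acetylide–ethylenediamine complex
Product: 9 2-methyldec-1-en-9-yne
Conditions: NaI (10 mol %), DMSO, 20 °C
Reagents that add atoms: none
Why: SN2 alkylation of acetylide by a primary halide in DMSO, assisted by Finkelstein exchange with iodide, is a standard route to terminal alkynes and leaves the isolated alkene untouched.

**Step 5**
Reactants: 9 2-methyldec-1-en-9-yne
Product: 11 (1E)-1-iodo-9-methyldeca-1,9-diene, via alkenylzirconocene chloride 10 (not isolated)
Conditions: Cp2Zr(H)Cl (1.1 equiv), THF, 20 °C; then I2, 0 °C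
Reagents that add atoms: iodine, II
Why: Hydrozirconation adds Zr–H syn across the terminal alkyne with zirconium at the terminal carbon (a 1,1-disubstituted alkene reacts far more slowly), and iodinolysis with retention should give the (E)-iodoalkene.

**Step 6**
Reactants: 12 (2Z)-pent-2-en-1-ol
Product: 13 (2Z)-1-bromopent-2-ene
Conditions: PBr3 (0.4 equiv), pyridine (cat.), Et2O, −10 °C; handled as a solution
Reagents that add atoms: phosphorus tribromide, BrP(Br)Br
Why: Bromination of a primary allylic alcohol with PBr3 at low temperature proceeds by SN2 displacement on the phosphite ester and should keep the Z geometry.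

**Step 7**
Reactants: 13 (2Z)-1-bromopent-2-ene; 14 ethynylmagnesium bromide
Product: 15 (4Z)-hept-4-en-1-yne
Conditions: CuCl (5 mol %), THF, 0 → 40 °C
Reagents that add atoms: none
Why: Copper-catalysed coupling of an alkynyl Grignard reagent with a primary allylic bromide should give the skipped enyne by attack at the unhindered CH2 terminus, with the Z alkene retained.

**Step 8**
Reactants: 15 (4Z)-hept-4-en-1-yne
Product: 16 2-[(1E,4Z)-hepta-1,4-dien-1-yl]-4,4,5,5-tetramethyl-1,3,2-dioxaborolane
Conditions: pinacolborane (1.1 equiv), Cp2Zr(H)Cl (5 mol %), Et3N (10 mol %), neat, sealed, 60 °C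
Reagents that add atoms: pinacolborane, CC1(C)OBOC1(C)C
Why: Zirconocene-catalysed syn hydroboration of a terminal alkyne places boron on the terminal carbon and should give the (E)-alkenylboronate, while the internal Z alkene does not react.

**Step 9**
Reactants: 4 methyl 3-methoxy-3-[(triethylsilyl)peroxy]butanoate (1.5 equiv); 11 (1E)-1-iodo-9-methyldeca-1,9-diene
Product: 19 methyl 2-[(3R,5S)-5-[(7E)-8-iodooct-7-en-1-yl]-3,5-dimethyl-1,2-dioxolan-3-yl]acetate, via peroxycarbenium ion 17 (not isolated), via tertiary carbenium ion 18 (not isolated)
Conditions: chiral acid A (5 mol %; one enantiomer of the imidodiphosphorimidate built from two 3,3'-bis[3,5-bis(trifluoromethyl)phenyl]-1,1'-bi-2-naphthol units with N-trifluoromethanesulfonyl groups on both phosphorus atoms, C74H33F30N3O8P2S2), CH2Cl2, 4 Å molecular sieves, −78 °C; Et3N quench; chromatography to remove the cis diastereomer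
Reagents that add atoms: none
Why: Proposed new method: the confined chiral acid removes the methoxy group of 4 (as methanol, silylated in the turnover step) to give peroxycarbenium ion 17 paired with the chiral anion, the CH2 terminus of the 1,1-disubstituted alkene of 11 adds to the carbenium carbon (C3–C4 bond, tertiary-cation-forming regiochemistry) to give 18, and the silylated distal peroxide oxygen collapses onto that cation (O1–C5 bond) with transfer of the triethylsilyl group to methanol, which regenerates the acid. The closest known reaction types are the SnCl4- or TiCl4-promoted (3+2) annulation of silyl peroxyketals with alkenes, which gives racemic 1,2-dioxolanes, and counteranion-directed additions of alkenes and silyl nucleophiles to oxocarbenium ions under imidodiphosphorimidate catalysis; the new element is their combination on a peroxycarbenium ion. The dioxolane closes by attack of an oxygen lone pair on a free tertiary carbenium centre in a five-membered array, a stepwise (3+2) annulation that is endo with respect to the original C=C (both alkene carbons end up in the ring) and is free of the geometric restriction of trig closures because the acceptor is a cation. C3 (R) is set in the C–C bond formation by the chiral anion, which must tell apart the CH3 and CH2CO2Me flanks of the planar ion (confined acids of this family distinguish methyl from larger alkyl groups in ketone additions); C5 (S) is set in the ring closure, where the anion bound to 18 and the weak intrinsic preference of the long chain to lie trans to the CH2CO2Me arm select the face of the cation. The step needs chemoselectivity for the 1,1-dialkyl alkene over the iodoalkene (tertiary cation versus secondary or α-iodo cation), ring closure rather than proton loss or capture of 18 by the ester carbonyl (non-basic, non-nucleophilic anion; only the peroxide pathway ends in irreversible silyl loss), and suppression of acid-induced O–O fragmentation of 4 (−78 °C).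

**Step 10**
Reactants: 19 methyl 2-[(3R,5S)-5-[(7E)-8-iodooct-7-en-1-yl]-3,5-dimethyl-1,2-dioxolan-3-yl]acetate; 16 2-[(1E,4Z)-hepta-1,4-dien-1-yl]-4,4,5,5-tetramethyl-1,3,2-dioxaborolane (1.3 equiv)
Product: 20 methyl 2-[(3R,5S)-3,5-dimethyl-5-[(7E,9E,12Z)-pentadeca-7,9,12-trien-1-yl]-1,2-dioxolan-3-yl]acetate
Conditions: PdCl2(dppf) (5 mol %; dppf = 1,1'-bis(diphenylphosphino)ferrocene), K3PO4 (3 equiv), THF/H2O 10:1, degassed, 20 °C
Reagents that add atoms: none
Why: Suzuki–Miyaura coupling of an (E)-iodoalkene with an (E)-alkenylboronate (divalent palladium precatalyst reduced in the flask to zerovalent palladium) proceeds with retention at both partners and should fix the (7E,9E)-diene beside the untouched (12Z)-alkene; palladium-catalysed couplings of halides carrying dialkyl peroxides are a known class, and the di-tertiary dioxolane has no α-hydrogen for base-induced fragmentation.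

**Compound list**

1 | methyl 3-methylbut-3-enoate | C=C(C)CC(=O)OC | starting material
2 | carbonyl oxide of methyl acetoacetate (4-methoxy-4-oxobutan-2-one O-oxide) | COC(=O)CC(C)=[O+][O-] | intermediate
3 | methyl 3-hydroperoxy-3-methoxybutanoate (racemic) | COC(=O)CC(C)(OC)OO | intermediate
4 | methyl 3-methoxy-3-[(triethylsilyl)peroxy]butanoate (racemic) | COC(=O)CC(C)(OC)OO[Si](CC)(CC)CC | intermediate
5 | 1-bromo-5-chloropentane | ClCCCCCBr | starting material
6 | 2-methylallylmagnesium chloride | C=C(C)C[Mg]Cl | starting material
7 | 8-chloro-2-methyloct-1-ene | C=C(C)CCCCCCCl | intermediate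
8 | lithium acetylide–ethylenediamine complex | [Li+].[C-]#C.NCCN | starting material
9 | 2-methyldec-1-en-9-yne | C=C(C)CCCCCCC#C | intermediate
10 | chlorobis(cyclopentadienyl)[(1E)-9-methyldeca-1,9-dien-1-yl]zirconium (cyclopentadienyl rings drawn σ-bonded) | C=C(C)CCCCCC/C=C/[Zr](Cl)(C1C=CC=C1)C1C=CC=C1 | intermediate
11 | (1E)-1-iodo-9-methyldeca-1,9-diene | C=C(C)CCCCCC/C=C/I | intermediate
12 | (2Z)-pent-2-en-1-ol | CC/C=C\CO | starting material
13 | (2Z)-1-bromopent-2-ene | CC/C=C\CBr | intermediate
14 | ethynylmagnesium bromide | C#C[Mg]Br | starting material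
15 | (4Z)-hept-4-en-1-yne | CC/C=C\CC#C | intermediate
16 | 2-[(1E,4Z)-hepta-1,4-dien-1-yl]-4,4,5,5-tetramethyl-1,3,2-dioxaborolane | CC/C=C\C/C=C/B1OC(C)(C)C(C)(C)O1 | intermediate
17 | peroxycarbenium ion [MeO2CCH2C(CH3)=O–OSiEt3]+ (ion pair with the catalyst anion) | COC(=O)CC(C)=[O+]O[Si](CC)(CC)CC | intermediate
18 | open-chain tertiary carbenium ion after C3–C4 bond formation, (R) at the peroxide-bearing carbon (ion pair with the catalyst anion) | I/C=C/CCCCCC[C+](C)C[C@](C)(CC(=O)OC)OO[Si](CC)(CC)CC | intermediate
19 | methyl 2-[(3R,5S)-5-[(7E)-8-iodooct-7-en-1-yl]-3,5-dimethyl-1,2-dioxolan-3-yl]acetate | I/C=C/CCCCCC[C@@]1(C)C[C@](C)(CC(=O)OC)OO1 | intermediate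
20 | methyl 2-[(3R,5S)-3,5-dimethyl-5-[(7E,9E,12Z)-pentadeca-7,9,12-trien-1-yl]-1,2-dioxolan-3-yl]acetate | CC/C=C\C/C=C/C=C/CCCCCC[C@@]1(C)C[C@](C)(CC(=O)OC)OO1 | target

**Totals**

Total step count: 10. Longest linear sequence: 5 steps (steps 3, 4, 5, 9, 10).

**Steps most likely to fail**

Step 9 (Proposed new method). What may go wrong: insufficient facial discrimination by the chiral ion pair at C3 or at C5, stalled catalyst turnover, or loss of cation 18 by proton elimination. Fallback with known chemistry: it sets out from 4 and 11 and uses the established stoichiometric form of the annulation (SnCl4, 1 equiv, CH2Cl2, −78 °C), which should give the dioxolane as a mixture of the trans and cis racemates. The trans racemate is 19 together with its enantiomer methyl 2-[(3S,5R)-5-[(7E)-8-iodooct-7-en-1-yl]-3,5-dimethyl-1,2-dioxolan-3-yl]acetate F1. It is separated from the cis pair on silica gel and resolved by preparative chromatography on a polysaccharide-based chiral stationary phase. The fallback comes back to the route at 19, before step 10.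

Step 10. What may go wrong: reductive cleavage of the O–O bond by low-valent palladium or phosphine, or base-induced β-elimination that opens the β-peroxy ester. Fallback without a transition metal: it sets out from 19. Ozonolysis of the iodoalkene (O3, CH2Cl2, −78 °C; Me2S) should give methyl 2-[(3R,5S)-3,5-dimethyl-5-(7-oxoheptyl)-1,2-dioxolan-3-yl]acetate F2. Wittig reaction of F2 with (formylmethylene)triphenylphosphorane (CH2Cl2, 40 °C) should give methyl 2-[(3R,5S)-3,5-dimethyl-5-[(7E)-9-oxonon-7-en-1-yl]-1,2-dioxolan-3-yl]acetate F3. The olefination partner is made from purchased (Z)-hex-3-en-1-ol: Mitsunobu reaction with 1-phenyl-1H-tetrazole-5-thiol (PPh3, diisopropyl azodicarboxylate) gives 5-{[(3Z)-hex-3-en-1-yl]sulfanyl}-1-phenyl-1H-tetrazole F4, and oxidation (H2O2, (NH4)6Mo7O24 cat., EtOH) gives 5-{[(3Z)-hex-3-en-1-yl]sulfonyl}-1-phenyl-1H-tetrazole F5. Julia–Kocienski olefination (F5 metalated with KN(SiMe3)2 in DME at −60 °C before F3 is added, so that no free base meets the ester) should form C9'=C10' with E selectivity. The fallback comes back to the route at 20.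

Step 1. What may go wrong: fragmentation of the primary ozonide in the wrong sense (to formaldehyde oxide and the keto ester), or cyclisation or elimination of the β-ester hydroperoxide on concentration. Fallback: it sets out from 1. Reductive ozonolysis (O3, CH2Cl2, −78 °C; Me2S) gives the same ketone whichever way the ozonide splits and affords methyl acetoacetate F6 (also a catalogue compound). Ketalisation with trimethyl orthoformate (TsOH cat., MeOH) gives methyl 3,3-dimethoxybutanoate F7. Acid-catalysed exchange of one methoxy group for hydroperoxide (anhydrous H2O2 in Et2O, cat. acid, 0 °C; the classical route from ketals to α-alkoxy hydroperoxides) comes back to the route at 3, before step 2.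

**Further compounds**

F1 | step 9 | methyl 2-[(3S,5R)-5-[(7E)-8-iodooct-7-en-1-yl]-3,5-dimethyl-1,2-dioxolan-3-yl]acetate | I/C=C/CCCCCC[C@]1(C)C[C@@](C)(CC(=O)OC)OO1
F2 | step 10 | methyl 2-[(3R,5S)-3,5-dimethyl-5-(7-oxoheptyl)-1,2-dioxolan-3-yl]acetate | O=CCCCCCC[C@@]1(C)C[C@](C)(CC(=O)OC)OO1
F3 | step 10 | methyl 2-[(3R,5S)-3,5-dimethyl-5-[(7E)-9-oxonon-7-en-1-yl]-1,2-dioxolan-3-yl]acetate | O=C/C=C/CCCCCC[C@@]1(C)C[C@](C)(CC(=O)OC)OO1
F4 | step 10 | 5-{[(3Z)-hex-3-en-1-yl]sulfanyl}-1-phenyl-1H-tetrazole | CC/C=C\CCSc1nnnn1-c1ccccc1
F5 | step 10 | 5-{[(3Z)-hex-3-en-1-yl]sulfonyl}-1-phenyl-1H-tetrazole | CC/C=C\CCS(=O)(=O)c1nnnn1-c1ccccc1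
F6 | step 1 | methyl acetoacetate | CC(=O)CC(=O)OC
F7 | step 1 | methyl 3,3-dimethoxybutanoate | COC(=O)CC(C)(OC)OC
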